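## Structural features

The target 22 (C28H24O4) is an achiral macrocyclic bis(bibenzyl). Four benzene rings A–D are joined in one 18-membered ring by two CH2CH2 bridges (A–B and C–D) and two diaryl ether oxygens (B–O–C and D–O–A). Ring A is a 1,2,4-trisubstituted phenol with OH para to the ring D oxygen and the bridge ortho to that oxygen. Ring B is a para-phenylene, ring D a meta-phenylene, and ring C carries OH and the ring B oxygen on adjacent carbons with its bridge para to the OH. There are no stereocentres; only alkene geometries and one transient sp3 carbon appear on the way, and all are erased. The fragile groups are the two free phenols (a hydroquinone mono aryl ether on ring A, a catechol mono aryl ether on ring C), which oxidise easily and are therefore unveiled last. The real difficulty is closing an 18-membered ring that contains a rigid para-phenylene while deciding which oxygenated carbon becomes ether and which stays OH. The key step exploits ring C: a C–OH carbon next to a carbon bonded to the ring B oxygen, bridge para to OH, is what results when the oxygen of one para-alkylphenol (ring B) adds to the ortho carbon of a second, oxidised para-alkylphenol (ring C).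

## Logic of the disconnections

22 ⇒ 21. Two chlorines (ring B, ortho to the ether oxygen), one bromine (ring C, ortho to OH) and a benzyl group on the ring A oxygen are added retrosynthetically. In the forward sense two C–Cl bonds, one C–Br bond and one O–CH2Ph bond are cut. These four groups are the control elements of the ring closure and the only protection the oxidation needs. The forward step must cleave all four in one reductive operation without touching the diaryl ethers.

21 ⇒ 19 (through 20). The bond between the ring B oxygen and the ring C carbon ortho to OH is cut, which opens the macrocycle to a flexible chain with two 2,6-dihalo-4-alkylphenols. This removes the only ring-forming problem. The forward step must oxidise ring C and not ring B, must couple oxygen to carbon and not carbon to carbon, and must do so within one molecule.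

19 ⇒ 18. The two phenolic O–H groups are masked as methoxymethyl acetals. The masked phenols let the aldehyde partners behave as normal electrophiles in olefination. Unmasking must leave the benzyl ether intact, which dilute acid does.

18 ⇒ 17. Both ethano bridges are traced back to C=C bonds. This allows both bridges to come from olefinations and to be saturated together in one operation. The reduction must spare four aryl halides and a benzyl ether, which rules out palladium-catalysed hydrogenation.

17 ⇒ 13 + 15, and 15 ⇒ 14. The C=C of the C–D bridge is cut between a ring D benzylic phosphonium centre and the aldehyde carbon of the dibrominated ring. The brominated ring enters last, after the only hydride reduction of the route. 15 comes from 14 by acetal protection.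

13 ⇒ 11 ⇒ 10. The C–P bond, then (through 12) the C–Br bond, then the benzylic C–OH are traced back to the ester of 10. The ester is a latent second benzylic handle that stays inert while the first bridge is made. Halide formation must be non-acidic because of the acetal.

10 ⇒ 6 + 8, and 8 ⇒ 7. The C=C of the A–B bridge is cut between the ring A benzylic phosphonium centre and the aldehyde carbon of the dichlorinated ring. Only aryl chlorides, which resist hydride, are present during the later ester reduction.

6 ⇒ 5 ⇒ 4. The C–P bond and the benzylic C–O bond are traced back to the formyl group of 4. That formyl group is the same one that activates the ether formation.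

4 ⇒ 2 + 3, and 2 ⇒ 1. The ring A carbon–oxygen bond of the D–O–A ether is cut, giving a fluoroarene activated by an ortho formyl group and a simple phenol. The ring A oxygen must be benzylated first, because a para phenoxide would shut down the substitution.

## Other disconnections considered

Alternative 1: The cut is the CH2–CH2 bond of the A–B bridge, reached through a carbinol. 22 would come from the racemic macrocyclic 1,2-diarylethanol A2, and A2 from the 19-membered dibenzyl ether A1, in which rings A and B are linked by CH2–O–CH2. In the forward key step n-BuLi would remove a benzylic proton of A1 and the alpha-alkoxy carbanion would undergo a [1,2]-Wittig shift (radical-pair dissociation and recombination), contracting the ring by one atom to A2. Deoxygenation and cleavage of two methyl ethers would follow.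
- In its favour: the large ring is first closed by an ordinary Williamson etherification, the carbon–carbon bond is then made intramolecularly, and deprotonation at either benzylic carbon converges on the same bibenzyl after deoxygenation. No halogen auxiliaries and no thallium are needed, so on reagent hazard it is the better plan.
- Against it here: n-BuLi can metalate ortho to the methoxy and aryloxy groups, the carbanion can shift into the arene instead, and radical-pair rearrangements are rarely clean. The step also creates a carbinol stereocentre that 22 does not contain.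
- Comparison: on structure the two plans are equal, since both define the 18-membered ring late and leave no lasting stereochemical issue. Mechanistically the chosen plan has its coupling site fixed by the halogens, while this one depends on kinetic acidity. On step economy it needs two to three operations after its key step against one, and both diaryl ethers must be made separately beforehand, so it should be somewhat longer.

Alternative 2: The cut is the bond between the D–A ether oxygen and its ring A carbon. The open precursor A3 has a free ring D phenol and, as ring A, a 4-fluorobenzaldehyde unit with the bridge ortho to fluorine. Cs2CO3 would form the phenoxide, which adds para to the formyl group, passes through a Meisenheimer complex and expels fluoride to give the macrocyclic aldehyde A4. Baeyer–Villiger (Dakin-type) oxidation, formate hydrolysis and cleavage of the ring C methyl ether would then lead to 22.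
- In its favour: the formyl group serves both as activator and as latent hydroxyl at exactly the right carbon, and there is no heavy-metal oxidant and no halogen overhead. In predictability of which atoms join it is at least the equal of the chosen plan, and in reagent safety it is better.
- Against it here: one para formyl group is a modest activator and the fluorine is flanked by the bridge, so the closure needs heat at high dilution with an aldehyde exposed to base. The methyl ether requires a boron trihalide at the end.
- Comparison: it closes the ring at the other ether, so the B–O–C ether needs its own earlier coupling. The mechanism is a two-electron polar substitution with no redox selectivity to worry about. After the ring closure it needs about three operations against one, while the chain assembly is of similar length.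

Alternative 3: The cut removes the two-carbon unit of the A–B bridge: both aryl–vinyl bonds of the macrocyclic (E)-stilbene A6 are disconnected, leaving the open diiodide A5 and (E)-1,2-bis(tributylstannyl)ethene A7. Forward, Pd(PPh3)4 (zerovalent palladium) would couple A7 first with the unhindered ring B iodide and then intramolecularly with the ring A iodide (double Stille coupling). Hydrogenation and cleavage of two methyl ethers would give 22.
- In its favour: two skeletal bonds and the ring form in one operation, which is better than the chosen key step on bond economy. The precursor needs no differentiated benzylic handles and only one preformed bridge, and the conditions are neutral.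
- Against it here: the first coupling is intermolecular with a bifunctional partner, so bridged dimers and oligomers compete. The ring A iodide is hindered by the ortho aryloxy group. A trans alkene between an ortho-linked and a para-linked ring is likely to strain the 18-membered ring and slow the closing step. It also generates stoichiometric organotin waste.
- Comparison: on toxic-metal load the two plans are roughly equal (tin against thallium). Mechanistically it is a catalytic cross-coupling rather than a stoichiometric oxidation. It needs two operations after the key step against one, and its shorter chain assembly could make it the equal of the chosen plan in total count if the ring closure proved efficient.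

Key step: step 13

Remarks on the chemistry:
- The benzylic Wittig reactions are assumed to give E/Z mixtures; these are carried forward unseparated because both alkenes are saturated in step 11.
- 19 (C35H28Br2Cl2O4) and 21 (C35H27BrCl2O4) differ by HBr and one ring bond, and removing benzyl, two Cl and one Br from 21 gives C28H24O4 = 22. The structures are mutually consistent and no correction was needed.
- The halogen pattern of 19 is kept as it stands. The changes lie in how 19 is reached: acetal protection of the dihalophenols (orthogonal to benzyl), the chlorinated ring installed before the hydride reduction, and one reduction for both alkenes.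

## Route

Step 1
Reactants: 1 2-fluoro-5-hydroxybenzaldehyde
Product: 2 5-(benzyloxy)-2-fluorobenzaldehyde
Conditions: BnBr, K2CO3, DMF, rt
Reagents that add atoms: benzyl bromide, BrCc1ccccc1
Why: Williamson etherification of the phenoxide; at room temperature the aryl fluoride is not displaced, and the benzyl ether removes the deactivating phenoxide before step 2 and later shields ring A from the oxidant.

Step 2
Reactants: 2 5-(benzyloxy)-2-fluorobenzaldehyde; 3 methyl 3-hydroxybenzoate
Product: 4 methyl 3-[4-(benzyloxy)-2-formylphenoxy]benzoate
Conditions: K2CO3, DMAc, 130 °C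
Reagents that add atoms: none
Why: Nucleophilic aromatic substitution by addition–elimination; the ortho formyl group stabilises the Meisenheimer complex and fluoride is the best leaving group for this mechanism, while dry carbonate in an aprotic solvent spares the methyl ester.

Step 3
Reactants: 4 methyl 3-[4-(benzyloxy)-2-formylphenoxy]benzoate
Product: 5 methyl 3-[4-(benzyloxy)-2-(hydroxymethyl)phenoxy]benzoate
Conditions: NaBH4, MeOH–THF, 0 °C
Reagents that add atoms: none
Why: Chemoselective borohydride reduction; the aldehyde is reduced far faster than the aryl ester at 0 °C.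

Step 4
Reactants: 5 methyl 3-[4-(benzyloxy)-2-(hydroxymethyl)phenoxy]benzoate
Product: 6 {5-(benzyloxy)-2-[3-(methoxycarbonyl)phenoxy]benzyl}triphenylphosphonium bromide
Conditions: PPh3·HBr, MeCN, reflux
Reagents that add atoms: triphenylphosphine hydrobromide, [Br-].[PH+](c1ccccc1)(c1ccccc1)c1ccccc1
Why: Direct conversion of a benzylic alcohol into its phosphonium salt (protonation, substitution by bromide, quaternisation of PPh3); the ester, the benzyl ether and the diaryl ether should tolerate this weakly acidic salt, and the ester-deactivated ring D should not undergo Friedel–Crafts closure.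

Step 5
Reactants: 7 3,5-dichloro-4-hydroxybenzaldehyde
Product: 8 3,5-dichloro-4-(methoxymethoxy)benzaldehyde
Conditions: MOMCl, iPr2NEt, CH2Cl2, 0 °C to rt
Reagents that add atoms: chloromethyl methyl ether, COCCl
Why: O-alkylation of the acidic, hindered phenol by an oxocarbenium-like electrophile; the acetal removes the phenoxide that would deactivate the aldehyde in the Wittig reaction and is cleavable later without loss of the benzyl ether.

Step 6
Reactants: 6 {5-(benzyloxy)-2-[3-(methoxycarbonyl)phenoxy]benzyl}triphenylphosphonium bromide; 8 3,5-dichloro-4-(methoxymethoxy)benzaldehyde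
Product: 10 methyl 3-[4-(benzyloxy)-2-{2-[3,5-dichloro-4-(methoxymethoxy)phenyl]ethenyl}phenoxy]benzoate as an E/Z mixture, via phosphonium ylide 9 (not isolated)
Conditions: K2CO3, 18-crown-6 (cat.), CH2Cl2, reflux
Reagents that add atoms: none
Why: Wittig olefination under solid–liquid phase-transfer conditions; the semi-stabilised benzylic ylide adds to the electron-poor aldehyde, and the mild carbonate base leaves the methyl ester, the acetal and the aryl chlorides untouched.

Step 7
Reactants: 10 methyl 3-[4-(benzyloxy)-2-{2-[3,5-dichloro-4-(methoxymethoxy)phenyl]ethenyl}phenoxy]benzoate (E/Z mixture)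
Product: 11 [3-(4-(benzyloxy)-2-{2-[3,5-dichloro-4-(methoxymethoxy)phenyl]ethenyl}phenoxy)phenyl]methanol (E/Z mixture)
Conditions: LiAlH4, THF, 0 °C
Reagents that add atoms: none
Why: Hydride reduction of the ester to the primary benzylic alcohol; at 0 °C aryl chlorides, the stilbene, the acetal and the benzyl ether are inert, and no aryl bromide is yet present.

Step 8
Reactants: 11 [3-(4-(benzyloxy)-2-{2-[3,5-dichloro-4-(methoxymethoxy)phenyl]ethenyl}phenoxy)phenyl]methanol (E/Z mixture)
Product: 13 [3-(4-(benzyloxy)-2-{2-[3,5-dichloro-4-(methoxymethoxy)phenyl]ethenyl}phenoxy)benzyl]triphenylphosphonium bromide (E/Z mixture), via benzylic bromide 12 (not isolated)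
Conditions: CBr4, PPh3, CH2Cl2, 0 °C; concentrate under high vacuum; then PPh3, toluene, 90 °C
Reagents that add atoms: tetrabromomethane, BrC(Br)(Br)Br; triphenylphosphine, c1ccc(cc1)P(c1ccccc1)c1ccccc1
Why: Appel bromination under neutral conditions (no free acid, so the acetal should survive), then SN2 quaternisation of PPh3 by the benzylic bromide, with the salt expected to precipitate from toluene.

Step 9
Reactants: 14 3,5-dibromo-4-hydroxybenzaldehyde
Product: 15 3,5-dibromo-4-(methoxymethoxy)benzaldehyde
Conditions: MOMCl, iPr2NEt, CH2Cl2, 0 °C to rt
Reagents that add atoms: chloromethyl methyl ether, COCCl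
Why: Same acetal protection as in step 5, for the same reasons.

Step 10
Reactants: 13 [3-(4-(benzyloxy)-2-{2-[3,5-dichloro-4-(methoxymethoxy)phenyl]ethenyl}phenoxy)benzyl]triphenylphosphonium bromide (E/Z mixture); 15 3,5-dibromo-4-(methoxymethoxy)benzaldehyde
Product: 17 4-(benzyloxy)-1-(3-{2-[3,5-dibromo-4-(methoxymethoxy)phenyl]ethenyl}phenoxy)-2-{2-[3,5-dichloro-4-(methoxymethoxy)phenyl]ethenyl}benzene as a mixture of alkene isomers, via phosphonium ylide 16 (not isolated)
Conditions: K2CO3, 18-crown-6 (cat.), CH2Cl2, reflux
Reagents that add atoms: none
Why: Second Wittig olefination of the same type as step 6; aryl bromides and chlorides are inert to the ylide and to carbonate.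

Step 11
Reactants: 17 4-(benzyloxy)-1-(3-{2-[3,5-dibromo-4-(methoxymethoxy)phenyl]ethenyl}phenoxy)-2-{2-[3,5-dichloro-4-(methoxymethoxy)phenyl]ethenyl}benzene (mixture of alkene isomers)
Product: 18 4-(benzyloxy)-1-(3-{2-[3,5-dibromo-4-(methoxymethoxy)phenyl]ethyl}phenoxy)-2-{2-[3,5-dichloro-4-(methoxymethoxy)phenyl]ethyl}benzene
Conditions: TsNHNH2 (large excess, in portions), NaOAc, DME–H2O, reflux
Reagents that add atoms: none
Why: Diimide reduction (concerted syn transfer of two hydrogens from HN=NH generated from the sulfonyl hydrazide); it saturates both stilbene bonds regardless of geometry and, unlike palladium-catalysed hydrogenation, leaves C–Br, C–Cl and O-benzyl bonds alone, with acetate buffering the sulfinic acid.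

Step 12
Reactants: 18 4-(benzyloxy)-1-(3-{2-[3,5-dibromo-4-(methoxymethoxy)phenyl]ethyl}phenoxy)-2-{2-[3,5-dichloro-4-(methoxymethoxy)phenyl]ethyl}benzene
Product: 19 4-[2-(3-{4-(benzyloxy)-2-[2-(3,5-dichloro-4-hydroxyphenyl)ethyl]phenoxy}phenyl)ethyl]-2,6-dibromophenol (open bisphenol)
Conditions: 3 M HCl, MeOH–THF, 50 °C
Reagents that add atoms: none
Why: Acid-catalysed acetal exchange with methanol; the electron-poor dihalophenols are good leaving groups, and the benzyl ether and the aryl halides are stable to dilute acid.

Step 13
Reactants: 19 4-[2-(3-{4-(benzyloxy)-2-[2-(3,5-dichloro-4-hydroxyphenyl)ethyl]phenoxy}phenyl)ethyl]-2,6-dibromophenol (open bisphenol)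
Product: 21 halogenated O-benzyl macrocycle (ring A O-benzyl; ring B 3,5-dichloro flanking the ether oxygen; ring C bromo ortho to OH), via bromo dienone 20 (not isolated)
Conditions: Tl(NO3)3·3H2O (3 equiv), MeOH–THF 4:1, 1 mM, −20 to 0 °C; then Zn dust, AcOH, rt
Reagents that add atoms: none
Why: Ligand exchange of the phenols at trivalent thallium followed by two-electron transfer (thallium leaves as the monovalent nitrate) turns the more easily oxidised 2,6-dibromophenol of ring C into a phenoxonium-type cation. The ring B phenol oxygen captures this cation at a bromine-bearing ortho carbon and gives the 6-aryloxy-6-bromocyclohexa-2,4-dienone 20; its sp3 carbon is a transient racemic stereocentre that needs no control because it is flattened again. Zinc in acetic acid then removes that bromine by two-electron reduction, as in the dehalogenation of an alpha-bromo ketone, and the resulting dienolate tautomerises to phenol 21. The closest known reaction type is the thallium trinitrate coupling of ortho,ortho-dihalophenols to isodityrosine-type macrocyclic diaryl ethers with zinc work-up. The 18-membered ring closes by intramolecular oxygen-to-carbon nucleophilic capture (a macroetherification at an electrophilic ring carbon), which high dilution favours over chain growth. Ring selection rests on the halogens: the dibromophenol should be the easier to oxidise and bromide the easier to expel reductively, so ring C becomes the hydroxy ether ring while ring B keeps both chlorines and serves only as the oxygen nucleophile. Because all four ortho positions are halogenated and both para positions are alkylated, carbon–carbon coupling is blocked, and any para capture by methanol should give quinol ethers that zinc returns to the starting phenol. The benzyl ether keeps ring A, a hydroquinone derivative, from being oxidised to a quinone.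

Step 14
Reactants: 21 halogenated O-benzyl macrocycle
Product: 22 target macrocycle CNP0135015.0 (rings A and C as free phenols, no halogen)
Conditions: H2 (1–3 atm), 10% Pd/C, Et3N, MeOH–EtOAc, rt
Reagents that add atoms: none
Why: Palladium-catalysed hydrogenolysis; the aryl C–Br bond, both aryl C–Cl bonds (assisted by the amine, which traps HX) and the benzylic C–O bond are cleaved in one operation, while the diaryl ethers and the arene rings are not reduced under these conditions.

## Compound list

1 | 2-fluoro-5-hydroxybenzaldehyde | O=Cc1cc(O)ccc1F | starting material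
2 | 5-(benzyloxy)-2-fluorobenzaldehyde | O=Cc1cc(OCc2ccccc2)ccc1F | intermediate
3 | methyl 3-hydroxybenzoate | COC(=O)c1cccc(O)c1 | starting material
4 | methyl 3-[4-(benzyloxy)-2-formylphenoxy]benzoate | COC(=O)c1cccc(Oc2ccc(OCc3ccccc3)cc2C=O)c1 | intermediate
5 | methyl 3-[4-(benzyloxy)-2-(hydroxymethyl)phenoxy]benzoate | COC(=O)c1cccc(Oc2ccc(OCc3ccccc3)cc2CO)c1 | intermediate
6 | {5-(benzyloxy)-2-[3-(methoxycarbonyl)phenoxy]benzyl}triphenylphosphonium bromide | COC(=O)c1cccc(Oc2ccc(OCc3ccccc3)cc2C[P+](c2ccccc2)(c2ccccc2)c2ccccc2)c1.[Br-] | intermediate
7 | 3,5-dichloro-4-hydroxybenzaldehyde | O=Cc1cc(Cl)c(O)c(Cl)c1 | starting material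
8 | 3,5-dichloro-4-(methoxymethoxy)benzaldehyde | COCOc1c(Cl)cc(C=O)cc1Cl | intermediate
9 | phosphonium ylide derived from 6 (not isolated) | COC(=O)c1cccc(Oc2ccc(OCc3ccccc3)cc2[CH-][P+](c2ccccc2)(c2ccccc2)c2ccccc2)c1 | intermediate
10 | methyl 3-[4-(benzyloxy)-2-{2-[3,5-dichloro-4-(methoxymethoxy)phenyl]ethenyl}phenoxy]benzoate, E/Z mixture (no alkene descriptor) | COC(=O)c1cccc(Oc2ccc(OCc3ccccc3)cc2C=Cc2cc(Cl)c(OCOC)c(Cl)c2)c1 | intermediate
11 | [3-(4-(benzyloxy)-2-{2-[3,5-dichloro-4-(methoxymethoxy)phenyl]ethenyl}phenoxy)phenyl]methanol, E/Z mixture | OCc1cccc(Oc2ccc(OCc3ccccc3)cc2C=Cc2cc(Cl)c(OCOC)c(Cl)c2)c1 | intermediate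
12 | 4-(benzyloxy)-1-[3-(bromomethyl)phenoxy]-2-{2-[3,5-dichloro-4-(methoxymethoxy)phenyl]ethenyl}benzene, E/Z mixture (not isolated) | BrCc1cccc(Oc2ccc(OCc3ccccc3)cc2C=Cc2cc(Cl)c(OCOC)c(Cl)c2)c1 | intermediate
13 | [3-(4-(benzyloxy)-2-{2-[3,5-dichloro-4-(methoxymethoxy)phenyl]ethenyl}phenoxy)benzyl]triphenylphosphonium bromide, E/Z mixture | c1ccccc1[P+](c1ccccc1)(c1ccccc1)Cc1cccc(Oc2ccc(OCc3ccccc3)cc2C=Cc2cc(Cl)c(OCOC)c(Cl)c2)c1.[Br-] | intermediate
14 | 3,5-dibromo-4-hydroxybenzaldehyde | O=Cc1cc(Br)c(O)c(Br)c1 | starting material
15 | 3,5-dibromo-4-(methoxymethoxy)benzaldehyde | COCOc1c(Br)cc(C=O)cc1Br | intermediate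
16 | phosphonium ylide derived from 13 (not isolated) | c1ccccc1[P+](c1ccccc1)(c1ccccc1)[CH-]c1cccc(Oc2ccc(OCc3ccccc3)cc2C=Cc2cc(Cl)c(OCOC)c(Cl)c2)c1 | intermediate
17 | 4-(benzyloxy)-1-(3-{2-[3,5-dibromo-4-(methoxymethoxy)phenyl]ethenyl}phenoxy)-2-{2-[3,5-dichloro-4-(methoxymethoxy)phenyl]ethenyl}benzene, mixture of alkene isomers | COCOc1c(Br)cc(cc1Br)C=Cc1cccc(Oc2ccc(OCc3ccccc3)cc2C=Cc2cc(Cl)c(OCOC)c(Cl)c2)c1 | intermediate
18 | 4-(benzyloxy)-1-(3-{2-[3,5-dibromo-4-(methoxymethoxy)phenyl]ethyl}phenoxy)-2-{2-[3,5-dichloro-4-(methoxymethoxy)phenyl]ethyl}benzene | COCOc1c(Br)cc(cc1Br)CCc1cccc(Oc2ccc(OCc3ccccc3)cc2CCc2cc(Cl)c(OCOC)c(Cl)c2)c1 | intermediate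
19 | open bisphenol: 4-[2-(3-{4-(benzyloxy)-2-[2-(3,5-dichloro-4-hydroxyphenyl)ethyl]phenoxy}phenyl)ethyl]-2,6-dibromophenol | O(Cc1ccccc1)c1ccc(Oc2cccc(CCc3cc(Br)c(O)c(Br)c3)c2)c(CCc2cc(Cl)c(O)c(Cl)c2)c1 | intermediate
20 | macrocyclic bromo dienone: ring C as a 6-aryloxy-2,6-dibromocyclohexa-2,4-dien-1-one, racemic at the sp3 carbon (not isolated) | O(Cc1ccccc1)c1ccc2c(c1)CCc1cc(Cl)c(c(Cl)c1)OC1(Br)C=C(C=C(Br)C1=O)CCc1cccc(c1)O2 | intermediate
21 | halogenated O-benzyl macrocycle (ring A O-benzyl, ring B dichloro ortho to the ether oxygen, ring C bromo ortho to OH) | O(Cc1ccccc1)c1ccc2c(c1)CCc1cc(Cl)c(c(Cl)c1)Oc1cc(cc(Br)c1O)CCc1cccc(c1)O2 | intermediate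
22 | CNP0135015.0, the 18-membered bis(bibenzyl) diphenol (achiral) | Oc1ccc2c(c1)CCc1ccc(cc1)Oc1cc(ccc1O)CCc1cccc(c1)O2 | target

## Step count and least certain steps

Total: 14 steps. Longest linear sequence: 12 steps (steps 1–4, 6–8, 10–14, from 1); steps 5 and 9 are one-step side branches.

**Step 13 (key step).** Three processes could go wrong:
- chain growth by intermolecular capture despite dilution;
- oxidation of the dichlorophenol instead of the dibromophenol, which would close the ring with the ring C oxygen and give the constitutional isomer, since the two dihalophenols differ only modestly in oxidation potential;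
- diversion to solvent adducts, or attack on the electron-rich ring A.

Fallback, setting out from 6 and returning at 22, closes the same B–O–C ether by copper catalysis:
- Wittig reaction of 6 with purchased 4-(methoxymethoxy)benzaldehyde (COCOc1ccc(C=O)cc1) under the conditions of step 6 would give methyl 3-[4-(benzyloxy)-2-{2-[4-(methoxymethoxy)phenyl]ethenyl}phenoxy]benzoate F1.
- LiAlH4 at 0 °C would give the benzylic alcohol F2.
- Appel bromination and quaternisation as in step 8 would give the phosphonium bromide F3.
- Wittig reaction with purchased 4-(benzyloxy)-3-bromobenzaldehyde (O=Cc1ccc(OCc2ccccc2)c(Br)c1) would give the bis-stilbene F4.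
- Diimide reduction would give the saturated bromide F5.
- Acidic methanolysis would free the ring B phenol F6.
- Intramolecular Ullmann etherification (CuI, N,N-dimethylglycine, Cs2CO3, dioxane, high dilution, 100 °C) would give the di-O-benzyl macrocycle F7.
- Hydrogenolysis of both benzyl ethers (H2, Pd/C) would give 22.

**Step 2.** Slow fluoride displacement is the likely problem, because the para benzyloxy group donates into the ring and the formyl group is the only activator; prolonged heating invites ester cleavage and aldehyde decomposition. Fallback from 3, returning at 4: benzylation of purchased 2-bromo-5-hydroxybenzaldehyde gives 5-(benzyloxy)-2-bromobenzaldehyde F8, which is joined to 3 by a copper-catalysed Ullmann ether synthesis (CuI, N,N-dimethylglycine, Cs2CO3, dioxane, 90 °C) to give 4.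

**Step 8.** Two processes threaten it: loss of the acetal through adventitious HBr, and quaternisation of PPh3 by residual bromoform, which would carry a dibromomethylphosphonium contaminant into step 10. Fallback from 11, returning at 17, runs entirely under basic conditions: MsCl, Et3N gives the benzylic methanesulfonate F9; Michaelis–Becker substitution with sodium diethyl phosphite gives the diethyl benzylphosphonate F10; Horner–Wadsworth–Emmons olefination with 15 (NaH, THF) gives 17, now mainly E at the new alkene.

**Step 11.** Incomplete saturation is the risk: diimide disproportionates faster than it adds to the ortho-substituted stilbene, so mono-alkenes may persist. Fallback from 17, returning at 18: homogeneous hydrogenation with RhCl(PPh3)3 under H2 in toluene–EtOH, a catalyst that does not insert into aryl halides or cleave benzyl ethers under these conditions. No new compound is made.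

**Step 14.** Stalling of the hydrodechlorination is the risk: the two C–Cl bonds flank the diaryl ether oxygen inside the macrocycle and the amine hydrohalides can slow the catalyst. Fallback from 21, returning at 22, in two stages: H2, Pd/C, NaOAc removes only the benzyl group and the bromine to give the dichloro diphenol macrocycle F11; a homogeneous palladium hydrodechlorination (Pd(OAc)2, tricyclohexylphosphine, sodium formate, DMF, 100 °C) then gives 22.

## Further compounds

F1 | step 13 | methyl 3-[4-(benzyloxy)-2-{2-[4-(methoxymethoxy)phenyl]ethenyl}phenoxy]benzoate, E/Z mixture | COC(=O)c1cccc(Oc2ccc(OCc3ccccc3)cc2C=Cc2ccc(OCOC)cc2)c1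
F2 | step 13 | [3-(4-(benzyloxy)-2-{2-[4-(methoxymethoxy)phenyl]ethenyl}phenoxy)phenyl]methanol, E/Z mixture | OCc1cccc(Oc2ccc(OCc3ccccc3)cc2C=Cc2ccc(OCOC)cc2)c1
F3 | step 13 | [3-(4-(benzyloxy)-2-{2-[4-(methoxymethoxy)phenyl]ethenyl}phenoxy)benzyl]triphenylphosphonium bromide, E/Z mixture | c1ccccc1[P+](c1ccccc1)(c1ccccc1)Cc1cccc(Oc2ccc(OCc3ccccc3)cc2C=Cc2ccc(OCOC)cc2)c1.[Br-]
F4 | step 13 | 4-(benzyloxy)-1-(3-{2-[4-(benzyloxy)-3-bromophenyl]ethenyl}phenoxy)-2-{2-[4-(methoxymethoxy)phenyl]ethenyl}benzene, mixture of alkene isomers | Brc1cc(ccc1OCc1ccccc1)C=Cc1cccc(Oc2ccc(OCc3ccccc3)cc2C=Cc2ccc(OCOC)cc2)c1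
F5 | step 13 | 4-(benzyloxy)-1-(3-{2-[4-(benzyloxy)-3-bromophenyl]ethyl}phenoxy)-2-{2-[4-(methoxymethoxy)phenyl]ethyl}benzene | Brc1cc(ccc1OCc1ccccc1)CCc1cccc(Oc2ccc(OCc3ccccc3)cc2CCc2ccc(OCOC)cc2)c1
F6 | step 13 | 4-{2-[5-(benzyloxy)-2-(3-{2-[4-(benzyloxy)-3-bromophenyl]ethyl}phenoxy)phenyl]ethyl}phenol | Brc1cc(ccc1OCc1ccccc1)CCc1cccc(Oc2ccc(OCc3ccccc3)cc2CCc2ccc(O)cc2)c1
F7 | step 13 | di-O-benzyl macrocycle (rings A and C O-benzyl, no halogen) | O(Cc1ccccc1)c1ccc2c(c1)CCc1ccc(cc1)Oc1cc(ccc1OCc1ccccc1)CCc1cccc(c1)O2
F8 | step 2 | 5-(benzyloxy)-2-bromobenzaldehyde | O=Cc1cc(OCc2ccccc2)ccc1Br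
F9 | step 8 | 3-(4-(benzyloxy)-2-{2-[3,5-dichloro-4-(methoxymethoxy)phenyl]ethenyl}phenoxy)benzyl methanesulfonate, E/Z mixture | CS(=O)(=O)OCc1cccc(Oc2ccc(OCc3ccccc3)cc2C=Cc2cc(Cl)c(OCOC)c(Cl)c2)c1
F10 | step 8 | diethyl [3-(4-(benzyloxy)-2-{2-[3,5-dichloro-4-(methoxymethoxy)phenyl]ethenyl}phenoxy)benzyl]phosphonate, E/Z mixture | CCOP(=O)(OCC)Cc1cccc(Oc2ccc(OCc3ccccc3)cc2C=Cc2cc(Cl)c(OCOC)c(Cl)c2)c1
F0 | step 11 | none | none
F11 | step 14 | dichloro diphenol macrocycle (ring B dichloro, rings A and C free phenols) | Oc1ccc2c(c1)CCc1cc(Cl)c(c(Cl)c1)Oc1cc(ccc1O)CCc1cccc(c1)O2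
A1 | alternative 1 | 19-membered macrocyclic dibenzyl ether, rings A and C O-methyl | COc1ccc2c(c1)COCc1ccc(cc1)Oc1cc(ccc1OC)CCc1cccc(c1)O2
A2 | alternative 1 | macrocyclic 1,2-diarylethanol, racemic | COc1ccc2c(c1)C(O)Cc1ccc(cc1)Oc1cc(ccc1OC)CCc1cccc(c1)O2
A3 | alternative 2 | open fluoro aldehyde with free ring D phenol, ring C O-methyl | O=Cc1ccc(F)c(c1)CCc1ccc(cc1)Oc1cc(ccc1OC)CCc1cccc(O)c1
A4 | alternative 2 | macrocyclic aldehyde, ring C O-methyl | O=Cc1ccc2c(c1)CCc1ccc(cc1)Oc1cc(ccc1OC)CCc1cccc(c1)O2
A5 | alternative 3 | open diiodide, rings A and C O-methyl | COc1ccc(Oc2cccc(CCc3ccc(OC)c(Oc4ccc(I)cc4)c3)c2)c(I)c1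
A6 | alternative 3 | macrocyclic (E)-stilbene, di-O-methyl | COc1ccc2c(c1)/C=C/c1ccc(cc1)Oc1cc(ccc1OC)CCc1cccc(c1)O2
A7 | alternative 3 | (E)-1,2-bis(tributylstannyl)ethene | CCCC[Sn](CCCC)(CCCC)/C=C/[Sn](CCCC)(CCCC)CCCC
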